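## Retrosynthetic overview

1. Target 8 ⇒ achiral hexaphenol 7 by cutting one O–CH3 bond. The methine of 7 carries two identical aryl groups, so O-methylating one of the two enantiotopic rings (at the oxygen para to the bridge) creates the (R)-centre.
2. 7 ⇒ two molecules of prenylated phloroacetophenone 3 plus 3-methylbutanal 4 (two aryl–CH bonds, through an ortho-quinone methide).
3. 3 ⇒ phloroacetophenone 1 plus prenyl bromide 2 (aryl–prenyl bond).
4. Ring order: no ring is built. Ring A (the methoxy ring) and ring B both come intact from 1 and stay identical until the last step.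

Assumption: the given SMILES encodes the (R)-configuration at the methine. The sense of induction of the chiral ligand in step 3 cannot be predicted, so the first run fixes which of its two commercial enantiomers delivers the (R)-product.

## Route

Step 1
Reactants: 1 1-(2,4,6-trihydroxyphenyl)ethanone (1.5 equiv); 2 1-bromo-3-methylbut-2-ene (1.0 equiv)
Product: 3 1-[2,4,6-trihydroxy-3-(3-methylbut-2-en-1-yl)phenyl]ethanone
Conditions: 10% aq. KOH (1.5 equiv), 0 °C to rt, 3 h; unreacted 1 recovered
Reagents that add atoms: none
Why: C-alkylation of the ambident phloroglucinol phenoxide in water, where solvation of the oxygens suppresses O-alkylation; the two free ring carbons of 1 are equivalent, so only one mono-prenyl isomer can form, and excess 1 limits double prenylation; no stereocentre.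

Step 2
Reactants: 3 1-[2,4,6-trihydroxy-3-(3-methylbut-2-en-1-yl)phenyl]ethanone (2.1 equiv); 4 3-methylbutanal (1.0 equiv)
Product: 7 1,1-bis[3-acetyl-2,4,6-trihydroxy-5-(3-methylbut-2-en-1-yl)phenyl]-3-methylbutane, via benzylic carbinol 5 (not isolated), via ortho-quinone methide 6 (not isolated)
Conditions: Et3N (0.3 equiv), MeCN, 50 °C, N2, 12 h
Reagents that add atoms: none
Why: base-catalysed hydroxyalkylation at the only free ring carbon of 3, loss of water to the ortho-quinone methide, then Michael-type Friedel–Crafts addition of a second molecule of 3; every ring position of the product is substituted so the reaction stops at the dimer, and the methine bears two identical aryl groups, so 7 is achiral.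

Step 3
Reactants: 7 1,1-bis[3-acetyl-2,4,6-trihydroxy-5-(3-methylbut-2-en-1-yl)phenyl]-3-methylbutane
Product: 8 1-[3-[(1R)-1-[3-acetyl-2,6-dihydroxy-4-methoxy-5-(3-methylbut-2-en-1-yl)phenyl]-3-methylbutyl]-2,4,6-trihydroxy-5-(3-methylbut-2-en-1-yl)phenyl]ethanone
Conditions: Cu(OAc)2 (10 mol%), Ph-BOX [2,2'-(propane-2,2-diyl)bis(4-phenyl-4,5-dihydrooxazole)] (12 mol%, enantiomer chosen for the (R)-methine), MeB(OH)2 (1.3 equiv), K2CO3 (20 mol%), 4 Å MS, dry air (1 atm), DCE, 45 °C, stopped at about 80% conversion; unreacted 7 recycled
Reagents that add atoms: methylboronic acid, CB(O)O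
Why: Proposed new method: a ligand-controlled desymmetrizing Chan–Lam O-methylation. Methylboronic acid does not methylate phenols without copper, so every O–CH3 bond is made by C–O reductive elimination from a BOX-ligated trivalent copper methyl aryloxide (formed by boron-to-copper transmetalation on divalent copper and disproportionation, with O2 returning monovalent copper to the divalent state). The oxygen methylated is the one copper holds as a six-membered keto-phenolate chelate with the acetyl group: the oxygen para to the acetyl cannot chelate, and of the two chelating oxygens the one beside the CH(isobutyl)aryl bridge is blocked by the ligand, which leaves the outer oxygen between acetyl and prenyl. The two outer oxygens of 7 are enantiotopic and their chelates to the chiral copper fragment are diastereomeric, because the phenyl wings of the ligand face either the second aryl ring or the isobutyl group above the bound ring; methylating the ring that then ranks higher sets the (R)-methine without touching it, and further methylation of the minor enantiomer to the achiral bis-ether should raise the ee with conversion. The closest known reaction types are the racemic Chan–Lam O-methylation of phenols with methylboronic acid, copper-catalysed enantioselective desymmetrizing C–O coupling of diarylmethines, and remote desymmetrization of bis(phenol) diarylmethines by peptide-catalysed O-acylation.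

## Compound list

1 | 1-(2,4,6-trihydroxyphenyl)ethanone (phloroacetophenone) | CC(=O)c1c(O)cc(O)cc1O | starting material
2 | 1-bromo-3-methylbut-2-ene (prenyl bromide) | CC(C)=CCBr | starting material
3 | 1-[2,4,6-trihydroxy-3-(3-methylbut-2-en-1-yl)phenyl]ethanone | CC(=O)c1c(O)cc(O)c(CC=C(C)C)c1O | intermediate
4 | 3-methylbutanal (isovaleraldehyde) | CC(C)CC=O | starting material
5 | 1-[2,4,6-trihydroxy-3-(1-hydroxy-3-methylbutyl)-5-(3-methylbut-2-en-1-yl)phenyl]ethanone, racemic benzylic carbinol, not isolated | CC(=O)c1c(O)c(CC=C(C)C)c(O)c(C(O)CC(C)C)c1O | intermediate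
6 | 4-acetyl-3,5-dihydroxy-6-(3-methylbutylidene)-2-(3-methylbut-2-en-1-yl)cyclohexa-2,4-dien-1-one, ortho-quinone methide, alkene geometry not defined, not isolated | CC(=O)C1=C(O)C(=CCC(C)C)C(=O)C(CC=C(C)C)=C1O | intermediate
7 | 1,1-bis[3-acetyl-2,4,6-trihydroxy-5-(3-methylbut-2-en-1-yl)phenyl]-3-methylbutane, achiral | CC(=O)c1c(O)c(CC=C(C)C)c(O)c(C(CC(C)C)c2c(O)c(CC=C(C)C)c(O)c(C(C)=O)c2O)c1O | intermediate
8 | 1-[3-[(1R)-1-[3-acetyl-2,6-dihydroxy-4-methoxy-5-(3-methylbut-2-en-1-yl)phenyl]-3-methylbutyl]-2,4,6-trihydroxy-5-(3-methylbut-2-en-1-yl)phenyl]ethanone | COc1c(CC=C(C)C)c(O)c([C@H](CC(C)C)c2c(O)c(CC=C(C)C)c(O)c(C(C)=O)c2O)c(O)c1C(C)=O | target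

## Step count and risks

Total steps: 3. Longest linear sequence: 3 (1 → 3 → 7 → 8).

**Most likely to fail: step 3 (the proposed new step).**
- Copper may deliver the methyl to the oxygen para to the acetyl or to the inner chelating oxygen.
- Remote enantio-discrimination may be low; larger aryl wings on the BOX ligand are the first variation, with crystallisation or chiral SFC to finish.
- The electron-rich hexaphenol may be oxidised under copper and air, or tie up copper as insoluble bis-chelates.
- Base and heat can reopen the aryl–CH bond through 6 and scramble or racemise the dimer, so the base is kept catalytic, the temperature low and work-up slightly acidic.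

The fallback uses only known chemistry. It sets out from 3 and comes back at 8. Compound 3 is treated with MOMCl (2.2 equiv) and iPr2NEt in CH2Cl2, which protects the two more accessible hydroxyls and leaves the chelated, prenyl-flanked one free, giving 1-[2-hydroxy-4,6-bis(methoxymethoxy)-3-(3-methylbut-2-en-1-yl)phenyl]ethanone F1. The remaining hydroxyl is methylated with Me2SO4 and K2CO3 in refluxing acetone to give 1-[2-methoxy-4,6-bis(methoxymethoxy)-3-(3-methylbut-2-en-1-yl)phenyl]ethanone F2. Both MOM groups are removed with 3 M HCl in MeOH at rt to give 1-[4,6-dihydroxy-2-methoxy-3-(3-methylbut-2-en-1-yl)phenyl]ethanone F3. F3, 3 and 4 (1:1:1) are condensed under the conditions of step 2, and the crossed dimer, racemic 1-[3-[1-[3-acetyl-2,6-dihydroxy-4-methoxy-5-(3-methylbut-2-en-1-yl)phenyl]-3-methylbutyl]-2,4,6-trihydroxy-5-(3-methylbut-2-en-1-yl)phenyl]ethanone F4, is separated from the two homodimers by chromatography. Preparative chiral SFC of F4 on an amylose tris(3,5-dimethylphenylcarbamate) phase then gives 8.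

**Second: step 1.** Mono-C-prenylation of phloroacetophenone is typically modest in yield, with double C-prenylation and O-prenylation as side reactions. The fallback sets out from 1 and comes back at 3. The non-chelated 4-hydroxyl of 1 is O-alkylated with 2 (K2CO3, acetone, reflux) to give 1-[2,6-dihydroxy-4-(3-methylbut-2-en-1-yloxy)phenyl]ethanone F5. An acid-clay [1,3]-shift of the prenyl group (montmorillonite K10 clay, CH2Cl2, rt) then moves it to the adjacent ring carbon; both ortho positions are equivalent, so the product is 3.

**Third: step 2.** The hydroxyalkylation may be slow, the aldehyde may self-condense, or 6 may tautomerise to a styrene before it is trapped. The fallback sets out from 3 and comes back at 7. Compound 3, 4 and morpholine in EtOH at rt give the isolable Mannich base 1-[2,4,6-trihydroxy-3-(3-methyl-1-morpholin-4-ylbutyl)-5-(3-methylbut-2-en-1-yl)phenyl]ethanone F6 (racemic). Heating F6 with a second equivalent of 3 in toluene at 90 °C eliminates morpholine to regenerate 6 in the presence of its trap, giving 7.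

Further compounds
F1 | step 3 | 1-[2-hydroxy-4,6-bis(methoxymethoxy)-3-(3-methylbut-2-en-1-yl)phenyl]ethanone | CC(=O)c1c(O)c(CC=C(C)C)c(OCOC)cc1OCOC
F2 | step 3 | 1-[2-methoxy-4,6-bis(methoxymethoxy)-3-(3-methylbut-2-en-1-yl)phenyl]ethanone | CC(=O)c1c(OC)c(CC=C(C)C)c(OCOC)cc1OCOC
F3 | step 3 | 1-[4,6-dihydroxy-2-methoxy-3-(3-methylbut-2-en-1-yl)phenyl]ethanone | CC(=O)c1c(OC)c(CC=C(C)C)c(O)cc1O
F4 | step 3 | racemic 1-[3-[1-[3-acetyl-2,6-dihydroxy-4-methoxy-5-(3-methylbut-2-en-1-yl)phenyl]-3-methylbutyl]-2,4,6-trihydroxy-5-(3-methylbut-2-en-1-yl)phenyl]ethanone | COc1c(CC=C(C)C)c(O)c(C(CC(C)C)c2c(O)c(CC=C(C)C)c(O)c(C(C)=O)c2O)c(O)c1C(C)=O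
F5 | step 1 | 1-[2,6-dihydroxy-4-(3-methylbut-2-en-1-yloxy)phenyl]ethanone | CC(=O)c1c(O)cc(OCC=C(C)C)cc1O
F6 | step 2 | 1-[2,4,6-trihydroxy-3-(3-methyl-1-morpholin-4-ylbutyl)-5-(3-methylbut-2-en-1-yl)phenyl]ethanone, racemic | CC(=O)c1c(O)c(CC=C(C)C)c(O)c(C(CC(C)C)N2CCOCC2)c1O
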